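Its constants were set for the occasion; what happens was integrated by code.

We decide to reckon this flask by hand, folded into one number, before any simulation is read.

solid substrate 0.12 M; solid reagent 0.120 M; time 20 min

    solid substrate ⇌ dissolved substrate, rate k1*(cs1 - [dissolved substrate]) while solid is left; crystals form when [dissolved substrate] > cs1 (cs1 = 0.055 M, k1 = 0.0049 s⁻¹)
    dissolved substrate + partner → target (k2 = 21 M⁻¹ s⁻¹)
    2 dissolved substrate → side product (k3 = 31 M⁻¹ s⁻¹)
    solid product ⇌ target, rate k4*(cs4 - [target]) while solid is left; crystals form when [target] > cs4 (cs4 = 1.4 mM, k4 = 0.29 s⁻¹)
    solid reagent ⇌ partner, rate k5*(cs5 - [partner]) while solid is left; crystals form when [partner] > cs5 (cs5 = 0.073 M, k5 = 0.0080 s⁻¹)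
    partner → decomposition product (k6 = 4.0 × 10⁻⁵ s⁻¹)

- percent here means solid substrate units held: one side product counts as two
- what is said of target includes solid product
- two of one species on the left: rate k times its square, two consumed each time
- solid substrate, solid product, solid reagent is a solid; its amount is given per volume of the solution
- at the start none of the solid substrate is in solution
- at the start none of the solid reagent is in solution
- dissolved substrate means what is dissolved; the solid is not counted in it
- run time (flask): 20 min

- how much target and solid product together there is at 20 min, in percent of the solid substrate charged
- concentration of dissolved substrate in solution at 20 min, in percent of saturation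

Solid substrate feeds the solution at about 0.269 mM s⁻¹ and solid reagent at up to 0.584 mM s⁻¹. While solid reagent lasts, we let partner level off at 0.0393 M, where its dissolving matches the substrate supply. Dissolved substrate then meets partner at 0.826 s⁻¹, faster than its dissolving coefficient 0.0049 s⁻¹, so we let what dissolves react at once, and [dissolved substrate] stands near 0.326 mM.

Our number is S, here 40.8, a selectivity factor: the rate at which partner uses dissolved substrate over the rate at which the side reaction uses it. So 2.39% of the supply becomes side product at the plateau.

One number is not enough: partner starts from zero and rises over 125 s. S grows with the square of [partner], so it passes one after about 19.6 s, and we count that stretch as lost. The substrate supply lasts 7.42 min, so the total loss is 6.79% and y comes to 93.2%. That supply ends before the reading, so we put sat under 0.594%.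

The forecast gives 91.5% and 0%, placing the side product “mostly early while little partner is in solution”. Its y stands below ours.

The simulation gives 92.5% and 0%, and the forecast holds within its margin. At 2.28 min partner used dissolved substrate 23 times as fast as the side reaction did, a value below our plateau S. The side product stood at 7.49% at 20.0 min, against our 6.79%.

For the flask read at 5.0 min, the same S and rise give 61.4% as target and solid product. That neighbour computes to 61.4%.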